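Read the flasks below by one number before touching a feed.

all flasks: free base 2.00 equiv; time 20 s
- autumn: electrophile 5.0 × 10⁻⁴ M (fed, over 12 s); nucleophile 1.30 equiv; all else is in the flask from the start; the feed brings no volume worth counting
- dawn: electrophile 5.0 × 10⁻⁴ M; nucleophile 1.30 equiv (fed, over 12 s); all else is in the flask from the start; the feed brings no volume worth counting
- spring: electrophile 5.0 × 10⁻⁴ M; nucleophile 1.30 equiv; everything together at the start

    electrophile + nucleophile → acid set free + target (k1 = 100 M⁻¹ s⁻¹)
    nucleophile + acid set free ⇌ protonated nucleophile, settled at all times (K2 = 27000 M⁻¹)
    acid set free + free base ⇌ salt of the base (K3 = 2.0 × 10⁵ M⁻¹, k3 = 1400 M⁻¹ s⁻¹)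
    acid set free + target → side product (k4 = 160 M⁻¹ s⁻¹)

* which flask leads in amount of target, in percent of the electrophile charged ("all alike" within 1.5 percentage points) (autumn / dawn / spring / all alike)
* how much target is there at the end, in percent of the electrophile charged: autumn
* how much target is there at the end, in percent of the electrophile charged: dawn
* how much target is there at the end, in percent of the electrophile charged: spring

Electrophile is the limiting reagent, with 1.30 equiv of nucleophile against it. A steady feed delivers its charge on average half the feed time late, whichever partner is fed. So I carry the exposure X, which is k₁ times the electrophile charge times the time, less half of any feed time. Writing the balance of electrophile under step 1, with the nucleophile counted as free, gives my estimate of the fraction x turned into target, where e is the equivalents of nucleophile: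

x = e(E − 1)/(eE − 1), with E = exp((e − 1)X)

autumn and dawn: X = 0.700, x = 50.3%

spring: X = 1.00, x = 60.3%

So at 20 s I expect target at x and the rest of the electrophile charge still unreacted, and I leave spring unfed, since a feed lowers X. I expect my figures to run high: at balance, with the nucleophile as charged in spring, protonated nucleophile exceeds acid set free by a factor of 18, so part of the nucleophile I counted as free is bound.

The forecast is lower than my reckoning, with 44% for autumn, 47% for dawn and 54% for spring. It leads with spring and says “the feeds mainly lose reaction time”.

The simulation gives 44.7% for autumn, 44.9% for dawn and 54.0% for spring, so spring leads.

Autumn over spring reads 0.828 in the simulation and 0.834 in my reckoning, though my figures stand above the simulated ones. A neighbour of autumn holds the equivalents and takes 1.3 × 10⁻⁴ M of electrophile, which brings X down to 0.182 and x to 19.6%. That neighbour gives 18.6% of target, and at 20.0 s it still holds 81% of its electrophile and 1.14 × 10⁻⁵ M of protonated nucleophile.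

(All constants were chosen freely; no experiment stands behind them.)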